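**Plan**

1. Cuts: (a) the diene at its central C(sp2)–C(sp2) bond and at the vinyl–CH3 bond (a 1,1-dibromoalkene is coupled with a western alkenylboronate, then methylated); (b) in the western 2,2,3-trimethyl-6-methylidenecyclohexyl ring, the bond between the methyl-bearing CH and the gem-dimethyl carbon, together with the exocyclic C=CH2; (c) in the eastern ring, the quaternary C–CH2 bond, the ring CH–(CH2)3O bond and the enal.
2. Enabling feature: in the western ring the exocyclic methylene carbon lies two bonds from the gem-dimethyl ring carbon (a homoallyl array). Both therefore come from one cyclopropylcarbinyl radical: opening of a gem-dimethylcyclopropane gives C=CH2 and a tertiary radical, which closes the six-membered ring onto a vinyl sulfone held on the same quaternary cyclopropane carbon.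
3. Forward order: western ring, steps 1–13 (cyclopropane lactone, alkylation, ring closure in step 9, alkenylboronate); eastern ring carried from 2,3-dimethylcyclohexenone, steps 14–26; union, methylation and desilylation, steps 27–29.
4. Stereochemistry: west, the ring CH next to CH2O comes from the enantioselective Rh-catalysed cyclopropanation and directs the new methine in the cyclisation (1,3-cis). East, CBS reduction, OH-directed epoxidation, anti Grignard addition and a stereospecific semipinacol shift set the two vicinal fully substituted carbons; tethered hydroboration sets the ring CH. Alkene geometry comes from the CrCl2 olefination, the trans-selective coupling with retention, and allylic strain in the enal.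

Key step: step 9

Remark on the chemistry: in 5–9 the configuration of the quaternary cyclopropane carbon is of no consequence, because it becomes the sp2 ring carbon of the exocyclic methylene in step 9; only the ring CH set in step 3 is carried into the target.

**Route**

Step 1
Reactants: 1 3-methylbut-2-en-1-ol
Product: 2 3-methylbut-2-en-1-yl bromoacetate
Conditions: bromoacetyl bromide, NaHCO3, MeCN, 0 °C
Reagents that add atoms: bromoacetyl bromide, BrCC(Br)=O
Why: O-acylation of the primary allylic alcohol by the acid bromide (esterification), with NaHCO3 taking up HBr.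

Step 2
Reactants: 2 3-methylbut-2-en-1-yl bromoacetate
Product: 3 3-methylbut-2-en-1-yl diazoacetate
Conditions: N,N'-ditosylhydrazine, DBU, THF, 0 °C
Reagents that add atoms: N,N'-ditosylhydrazine, Cc1ccc(cc1)S(=O)(=O)NNS(=O)(=O)c1ccc(C)cc1
Why: N-alkylation of the sulfonylhydrazide by the α-bromo ester and twofold sulfinate elimination should give the diazoacetate (diazo synthesis from bromoacetates).

Step 3
Reactants: 3 3-methylbut-2-en-1-yl diazoacetate
Product: 4 (1S,5R)-6,6-dimethyl-3-oxabicyclo[3.1.0]hexan-2-one
Conditions: Rh2(5S-MEPY)4 (dirhodium tetrakis[methyl (5S)-2-oxopyrrolidine-5-carboxylate], 0.5 mol%), CH2Cl2, reflux, slow addition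
Reagents that add atoms: none
Why: Intramolecular carbenoid cyclopropanation of the trisubstituted alkene; the chiral carboxamidate ligands select the alkene face and the five-membered lactone forces cis fusion, so both ring-fusion carbons are set here.

Step 4
Reactants: 4 (1S,5R)-6,6-dimethyl-3-oxabicyclo[3.1.0]hexan-2-one
Product: 5 (1S,5S)-1-(but-3-en-1-yl)-6,6-dimethyl-3-oxabicyclo[3.1.0]hexan-2-one
Conditions: LDA, THF, −78 °C; 4-iodobut-1-ene, DMPU, −78 to −30 °C
Reagents that add atoms: 4-iodobut-1-ene, C=CCCI
Why: Lactone enolate alkylation; the cyclopropyl enolate can react only on the face that keeps the bicycle cis-fused, so the chain enters with retention and the ring CH is untouched.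

Step 5
Reactants: 5 (1S,5S)-1-(but-3-en-1-yl)-6,6-dimethyl-3-oxabicyclo[3.1.0]hexan-2-one
Product: 6 [(1S,3S)-1-(but-3-en-1-yl)-2,2-dimethylcyclopropane-1,3-diyl]dimethanol (the two CH2OH groups cis)
Conditions: LiAlH4, THF, 0 °C
Reagents that add atoms: none
Why: Hydride reduction of the lactone to the diol; no stereocentre is involved.

Step 6
Reactants: 6 [(1S,3S)-1-(but-3-en-1-yl)-2,2-dimethylcyclopropane-1,3-diyl]dimethanol
Product: 7 [(1S,3S)-1-(but-3-en-1-yl)-3-(tert-butyldimethylsilyloxymethyl)-2,2-dimethylcyclopropyl]methanol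
Conditions: TBSCl, imidazole, CH2Cl2, −20 °C
Reagents that add atoms: tert-butyldimethylsilyl chloride, CC(C)(C)[Si](C)(C)Cl
Why: Selective silylation; the CH2OH on the ring CH should react faster than the neopentyl-type CH2OH on the quaternary carbon.

Step 7
Reactants: 7 [(1S,3S)-1-(but-3-en-1-yl)-3-(tert-butyldimethylsilyloxymethyl)-2,2-dimethylcyclopropyl]methanol
Product: 8 [(1S,3S)-3-(tert-butyldimethylsilyloxymethyl)-2,2-dimethyl-1-[(3E)-4-(phenylsulfonyl)but-3-en-1-yl]cyclopropyl]methanol
Conditions: phenyl vinyl sulfone, second-generation Hoveyda–Grubbs catalyst RuCl2(H2IMes)(=CH-C6H4-2-OiPr) (5 mol%), CH2Cl2, 40 °C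
Reagents that add atoms: phenyl vinyl sulfone, C=CS(=O)(=O)c1ccccc1
Why: Olefin cross-metathesis of the terminal alkene with the electron-poor sulfone should give the (E)-vinyl sulfone, the radical acceptor for step 9.

Step 8
Reactants: 8 [(1S,3S)-3-(tert-butyldimethylsilyloxymethyl)-2,2-dimethyl-1-[(3E)-4-(phenylsulfonyl)but-3-en-1-yl]cyclopropyl]methanol
Product: 9 O-pentafluorophenyl thionocarbonate of 8 (ROC(=S)OC6F5 on the CH2O of the quaternary cyclopropane carbon)
Conditions: pentafluorophenyl chlorothionoformate, pyridine, CH2Cl2, 0 °C to rt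
Reagents that add atoms: pentafluorophenyl chlorothionoformate, S=C(Cl)Oc1c(F)c(F)c(F)c(F)c1F
Why: O-thioacylation of the remaining primary alcohol installs the radical leaving group (Barton–McCombie precursor for a primary alcohol) without substitution at the ionisation-prone cyclopropylcarbinyl carbon.

Step 9
Reactants: 9 O-pentafluorophenyl thionocarbonate of 8
Product: 10 tert-butyl(dimethyl){[(1R,3S)-2,2-dimethyl-6-methylidene-3-(phenylsulfonylmethyl)cyclohexyl]methoxy}silane
Conditions: Bu3SnH, AIBN (cat.), toluene, 110 °C, syringe-pump addition, 5 mM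
Reagents that add atoms: none
Why: Bu3Sn• adds to the C=S group and the adduct fragments (Barton–McCombie radical generation) to the primary cyclopropylcarbinyl radical, which opens by scission of the bond between the quaternary and the gem-dimethyl cyclopropane carbons; this strain-releasing step creates the exocyclic C=CH2 and a nucleophilic tertiary radical, which adds to the β-carbon of the vinyl sulfone and so forms the bond between the gem-dimethyl carbon and the future methyl-bearing CH, the α-sulfonyl radical then taking H from Bu3SnH. The closest known reaction types are the radical-clock opening of cyclopropylcarbinyl radicals and the tin hydride mediated Giese cyclisation onto a vinyl sulfone. The six-membered ring closes in the 6-exo-trig mode. The new methine stereocentre is controlled by the ring CH that carries CH2OTBS: in the chair-like transition state, allylic strain at the planar radical centre keeps the CH2OTBS group pseudo-equatorial (its H eclipses a radical methyl) and the sulfonylvinyl arm is pseudo-equatorial as well, which should give the 1,3-cis ring. The step needs cleavage of the more substituted cyclopropane bond, secured by the two methyl groups (tertiary against secondary radical, no stabilising group on the CH), and cyclisation faster than reduction or 1,5-hydrogen transfer, secured by the electron-poor acceptor and slow addition of the stannane at high dilution.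

Step 10
Reactants: 10 tert-butyl(dimethyl){[(1R,3S)-2,2-dimethyl-6-methylidene-3-(phenylsulfonylmethyl)cyclohexyl]methoxy}silane
Product: 11 tert-butyl(dimethyl){[(1R,3S)-2,2,3-trimethyl-6-methylidenecyclohexyl]methoxy}silane
Conditions: sodium amalgam (6% Na in Hg), MeOH/THF, −20 °C
Reagents that add atoms: none
Why: Reductive desulfonylation by electron transfer turns the helper CH2SO2Ph into the ring methyl group without touching the alkene or the silyl ether.

Step 11
Reactants: 11 tert-butyl(dimethyl){[(1R,3S)-2,2,3-trimethyl-6-methylidenecyclohexyl]methoxy}silane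
Product: 12 [(1R,3S)-2,2,3-trimethyl-6-methylidenecyclohexyl]methanol
Conditions: HF·pyridine, pyridine, THF, 0 °C to rt
Reagents that add atoms: none
Why: Fluoride-mediated desilylation under buffered conditions that leave the exocyclic alkene in place.

Step 12
Reactants: 12 [(1R,3S)-2,2,3-trimethyl-6-methylidenecyclohexyl]methanol
Product: 13 (1R,3S)-2,2,3-trimethyl-6-methylidenecyclohexane-1-carbaldehyde
Conditions: Dess–Martin periodinane, NaHCO3, CH2Cl2, 0 °C; used crude
Reagents that add atoms: none
Why: Dess–Martin oxidation under buffered, non-basic conditions, so that the α-stereocentre is not epimerised and the β,γ-alkene does not move into conjugation.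

Step 13
Reactants: 13 (1R,3S)-2,2,3-trimethyl-6-methylidenecyclohexane-1-carbaldehyde
Product: 14 4,4,5,5-tetramethyl-2-{(E)-2-[(1R,3S)-2,2,3-trimethyl-6-methylidenecyclohexyl]ethenyl}-1,3,2-dioxaborolane
Conditions: 2-(dichloromethyl)-4,4,5,5-tetramethyl-1,3,2-dioxaborolane, CrCl2, LiI, THF, rt
Reagents that add atoms: 2-(dichloromethyl)-4,4,5,5-tetramethyl-1,3,2-dioxaborolane, ClC(Cl)B1OC(C)(C)C(C)(C)O1
Why: Takai–Utimoto-type olefination with a geminal dichromium boronate; anti elimination from the adduct should give the (E)-alkenylboronate, and the neutral medium protects the α-stereocentre.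

Step 14
Reactants: 15 2,3-dimethylcyclohex-2-en-1-one
Product: 16 (1R)-2,3-dimethylcyclohex-2-en-1-ol
Conditions: (S)-2-methyl-CBS-oxazaborolidine (10 mol%), BH3·SMe2, THF, −20 °C
Reagents that add atoms: none
Why: Corey–Bakshi–Shibata reduction; with the substituted alkenyl side as the large group the (S)-catalyst should deliver hydride to the face that gives the (R)-allylic alcohol.

Step 15
Reactants: 16 (1R)-2,3-dimethylcyclohex-2-en-1-ol
Product: 17 (2R)-1,6-dimethyl-7-oxabicyclo[4.1.0]heptan-2-ol, epoxide cis to the hydroxyl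
Conditions: VO(acac)2 (2 mol%), t-BuOOH, CH2Cl2, 0 °C
Reagents that add atoms: tert-butyl hydroperoxide, CC(C)(C)OO
Why: Hydroxyl-directed vanadium-catalysed epoxidation of the allylic alcohol delivers oxygen to the face of the OH group.

Step 16
Reactants: 17 (2R)-1,6-dimethyl-7-oxabicyclo[4.1.0]heptan-2-ol
Product: 18 1,6-dimethyl-7-oxabicyclo[4.1.0]heptan-2-one (single enantiomer, epoxide as in 17)
Conditions: Dess–Martin periodinane, NaHCO3, CH2Cl2, rt
Reagents that add atoms: none
Why: Dess–Martin oxidation of the secondary alcohol; the epoxide stereocentres now carry the chirality.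

Step 17
Reactants: 18 1,6-dimethyl-7-oxabicyclo[4.1.0]heptan-2-one
Product: 19 1,6-dimethyl-2-(prop-2-en-1-yl)-7-oxabicyclo[4.1.0]heptan-2-ol, hydroxyl cis and allyl trans to the epoxide oxygen
Conditions: allylmagnesium bromide, THF, −78 °C
Reagents that add atoms: allylmagnesium bromide, C=CC[Mg]Br
Why: Grignard 1,2-addition to the α,β-epoxy ketone from the face opposite the epoxide oxygen places the allyl group anti to the C–O bond that will break in step 18.

Step 18
Reactants: 19 1,6-dimethyl-2-(prop-2-en-1-yl)-7-oxabicyclo[4.1.0]heptan-2-ol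
Product: 20 (2R,3S)-3-hydroxy-2,3-dimethyl-2-(prop-2-en-1-yl)cyclohexan-1-one
Conditions: ZnBr2, CH2Cl2, 0 °C
Reagents that add atoms: none
Why: Semipinacol rearrangement of the 2,3-epoxy alcohol; the allyl group shifts anti to the breaking C–O bond with inversion at the proximal epoxide carbon while the distal C–O bond is kept, which fixes the quaternary carbon and the tertiary carbinol stereospecifically.

Step 19
Reactants: 20 (2R,3S)-3-hydroxy-2,3-dimethyl-2-(prop-2-en-1-yl)cyclohexan-1-one
Product: 21 (2R,3S)-2,3-dimethyl-2-(prop-2-en-1-yl)-3-(triethylsilyloxy)cyclohexan-1-one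
Conditions: TESOTf, 2,6-lutidine, CH2Cl2, −78 to 0 °C
Reagents that add atoms: triethylsilyl trifluoromethanesulfonate, CC[Si](CC)(CC)OS(=O)(=O)C(F)(F)F
Why: Silylation of the tertiary alcohol blocks retro-aldol cleavage in the basic steps that follow.

Step 20
Reactants: 21 (2R,3S)-2,3-dimethyl-2-(prop-2-en-1-yl)-3-(triethylsilyloxy)cyclohexan-1-one
Product: 22 (5S,6R)-5,6-dimethyl-6-(prop-2-en-1-yl)-5-(triethylsilyloxy)cyclohex-1-en-1-yl trifluoromethanesulfonate
Conditions: KHMDS, THF, −78 °C; PhNTf2
Reagents that add atoms: N-phenylbis(trifluoromethanesulfonimide), O=S(=O)(N(c1ccccc1)S(=O)(=O)C(F)(F)F)C(F)(F)F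
Why: Enolisation at the only enolisable α-carbon and O-triflation give the enol triflate regiospecifically.

Step 21
Reactants: 22 (5S,6R)-5,6-dimethyl-6-(prop-2-en-1-yl)-5-(triethylsilyloxy)cyclohex-1-en-1-yl trifluoromethanesulfonate
Product: 23 tert-butyl{3-[(5S,6S)-5,6-dimethyl-6-(prop-2-en-1-yl)-5-(triethylsilyloxy)cyclohex-1-en-1-yl]propoxy}dimethylsilane
Conditions: allyl tert-butyldimethylsilyl ether, 9-BBN, THF, rt; then 22, Pd(dppf)Cl2 (5 mol%), AsPh3, Cs2CO3, DMF/H2O, rt to 50 °C
Reagents that add atoms: allyloxy(tert-butyl)dimethylsilane, C=CCO[Si](C)(C)C(C)(C)C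
Why: B-alkyl Suzuki–Miyaura coupling of the enol triflate with the in-situ alkylborane attaches the protected 3-hydroxypropyl chain and leaves a trisubstituted ring alkene.

Step 22
Reactants: 23 tert-butyl{3-[(5S,6S)-5,6-dimethyl-6-(prop-2-en-1-yl)-5-(triethylsilyloxy)cyclohex-1-en-1-yl]propoxy}dimethylsilane
Product: 25 diol: ring secondary alcohol plus 3-hydroxypropyl on the quaternary carbon (stereochemistry as in the SMILES), via cyclic thexylborane 24 (not isolated)
Conditions: thexylborane, THF, −10 °C to rt; then NaOH, H2O2, 0 °C to rt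
Reagents that add atoms: hydrogen peroxide, OO
Why: Cyclic hydroboration; the borane first adds to the terminal allyl group and the tethered B–H then adds intramolecularly and anti-Markovnikov to the ring alkene from the face of the tether, so the new ring hydrogen is cis to the quaternary-carbon chain, and oxidation with retention gives the diol.

Step 23
Reactants: 25 diol
Product: 26 keto aldehyde: 3-[(1S,2S,6S)-2-(3-tert-butyldimethylsilyloxypropyl)-1,6-dimethyl-3-oxo-6-(triethylsilyloxy)cyclohexyl]propanal (configuration as in the SMILES)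
Conditions: Dess–Martin periodinane (3 equiv), NaHCO3, CH2Cl2, 0 °C to rt
Reagents that add atoms: none
Why: Twofold Dess–Martin oxidation; the non-basic medium keeps the new α-stereocentre of the ketone.

Step 24
Reactants: 26 keto aldehyde
Product: 27 1,1-dibromoalkene ketone (CHO converted into CH=CBr2)
Conditions: CBr4, PPh3, 2,6-lutidine, CH2Cl2, 0 °C
Reagents that add atoms: carbon tetrabromide, BrC(Br)(Br)Br
Why: Ramirez dibromo-olefination (first stage of the Corey–Fuchs sequence) is selective for the aldehyde over the hindered ketone.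

Step 25
Reactants: 27 1,1-dibromoalkene ketone
Product: 28 tertiary allylic alcohol (isopropenyl carbinol, either epimer at the new carbinol carbon)
Conditions: isopropenylmagnesium bromide, anhydrous CeCl3, THF, −78 °C
Reagents that add atoms: isopropenylmagnesium bromide, CC(=C)[Mg]Br
Why: Organocerium 1,2-addition to the hindered, enolisable ketone without enolisation or halogen–metal exchange; the new carbinol centre is removed in step 26.

Step 26
Reactants: 28 tertiary allylic alcohol
Product: 29 (2Z)-2-[(2R,3S,4S)-3-(4,4-dibromobut-3-en-1-yl)-2-(3-tert-butyldimethylsilyloxypropyl)-3,4-dimethyl-4-(triethylsilyloxy)cyclohexylidene]propanal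
Conditions: pyridinium chlorochromate, 4 Å molecular sieves, CH2Cl2, rt
Reagents that add atoms: pyridinium chlorochromate, [O-][Cr](=O)(=O)Cl.c1cc[nH+]cc1
Why: Babler–Dauben oxidative transposition (sigmatropic 1,3-shift of the chromate ester, then oxidation); the (Z)-enal is expected because the methyl group avoids the branched ring CH and the smaller, rotatable formyl group takes the position syn to it (allylic strain).

Step 27
Reactants: 14 western (E)-alkenylboronate; 29 eastern dibromoalkene enal
Product: 30 (1E,3Z)-3-bromodiene: alkenyl group joined trans to the CH2 chain, one Br kept (bis-silyl ether)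
Conditions: Pd(PPh3)4 (5 mol%), TlOEt, THF/H2O, rt
Reagents that add atoms: none
Why: Suzuki–Miyaura coupling of a 1,1-dibromoalkene; oxidative addition occurs at the less hindered C–Br bond trans to the alkyl chain, and coupling with retention at both partners sets the (E)-disubstituted alkene and the relative position of chain and western ring.

Step 28
Reactants: 30 (1E,3Z)-3-bromodiene
Product: 31 bis-silyl ether of the target (primary OTBS, tertiary OTES)
Conditions: Me2Zn, Pd(t-Bu3P)2 (5 mol%), THF, 0 °C to rt
Reagents that add atoms: dimethylzinc, C[Zn]C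
Why: Negishi methylation of the 2-bromo-1,3-diene; the bulky phosphine favours retention, completing the (E,E)-diene, and dimethylzinc alone should not add to the hindered enal.

Step 29
Reactants: 31 bis-silyl ether of the target
Product: 32 CNP0155943.1
Conditions: HF·pyridine, pyridine, THF, 0 °C to rt
Reagents that add atoms: none
Why: Fluoride desilylation removes both silyl ethers under buffered conditions that should spare the enal, the diene and the exocyclic alkene.

**Compound list**

1 | 3-methylbut-2-en-1-ol | CC(C)=CCO | starting material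
2 | 3-methylbut-2-en-1-yl bromoacetate | CC(C)=CCOC(=O)CBr | intermediate
3 | 3-methylbut-2-en-1-yl diazoacetate | CC(C)=CCOC(=O)C=[N+]=[N-] | intermediate
4 | (1S,5R)-6,6-dimethyl-3-oxabicyclo[3.1.0]hexan-2-one | CC1(C)[C@H]2[C@@H]1C(=O)OC2 | intermediate
5 | (1S,5S)-1-(but-3-en-1-yl)-6,6-dimethyl-3-oxabicyclo[3.1.0]hexan-2-one | CC1(C)[C@H]2[C@]1(CCC=C)C(=O)OC2 | intermediate
6 | [(1S,3S)-1-(but-3-en-1-yl)-2,2-dimethylcyclopropane-1,3-diyl]dimethanol | CC1(C)[C@H](CO)[C@@]1(CO)CCC=C | intermediate
7 | [(1S,3S)-1-(but-3-en-1-yl)-3-(tert-butyldimethylsilyloxymethyl)-2,2-dimethylcyclopropyl]methanol | CC1(C)[C@H](CO[Si](C)(C)C(C)(C)C)[C@@]1(CO)CCC=C | intermediate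
8 | [(1S,3S)-3-(tert-butyldimethylsilyloxymethyl)-2,2-dimethyl-1-[(3E)-4-(phenylsulfonyl)but-3-en-1-yl]cyclopropyl]methanol | CC1(C)[C@H](CO[Si](C)(C)C(C)(C)C)[C@@]1(CO)CC/C=C/S(=O)(=O)c1ccccc1 | intermediate
9 | O-pentafluorophenyl O-{[(1S,3S)-3-(tert-butyldimethylsilyloxymethyl)-2,2-dimethyl-1-[(3E)-4-(phenylsulfonyl)but-3-en-1-yl]cyclopropyl]methyl} thiocarbonate | CC1(C)[C@H](CO[Si](C)(C)C(C)(C)C)[C@@]1(COC(=S)Oc1c(F)c(F)c(F)c(F)c1F)CC/C=C/S(=O)(=O)c1ccccc1 | intermediate
10 | tert-butyl(dimethyl){[(1R,3S)-2,2-dimethyl-6-methylidene-3-(phenylsulfonylmethyl)cyclohexyl]methoxy}silane | C=C1CC[C@H](CS(=O)(=O)c2ccccc2)C(C)(C)[C@@H]1CO[Si](C)(C)C(C)(C)C | intermediate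
11 | tert-butyl(dimethyl){[(1R,3S)-2,2,3-trimethyl-6-methylidenecyclohexyl]methoxy}silane | C=C1CC[C@H](C)C(C)(C)[C@@H]1CO[Si](C)(C)C(C)(C)C | intermediate
12 | [(1R,3S)-2,2,3-trimethyl-6-methylidenecyclohexyl]methanol | C=C1CC[C@H](C)C(C)(C)[C@@H]1CO | intermediate
13 | (1R,3S)-2,2,3-trimethyl-6-methylidenecyclohexane-1-carbaldehyde | C=C1CC[C@H](C)C(C)(C)[C@@H]1C=O | intermediate
14 | 4,4,5,5-tetramethyl-2-{(E)-2-[(1R,3S)-2,2,3-trimethyl-6-methylidenecyclohexyl]ethenyl}-1,3,2-dioxaborolane | C=C1CC[C@H](C)C(C)(C)[C@@H]1/C=C/B1OC(C)(C)C(C)(C)O1 | intermediate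
15 | 2,3-dimethylcyclohex-2-en-1-one | CC1=C(C)C(=O)CCC1 | starting material
16 | (1R)-2,3-dimethylcyclohex-2-en-1-ol | CC1=C(C)[C@H](O)CCC1 | intermediate
17 | (2R)-1,6-dimethyl-7-oxabicyclo[4.1.0]heptan-2-ol, epoxide cis to OH | O[C@@H]1CCC[C@]2(C)O[C@]12C | intermediate
18 | 1,6-dimethyl-7-oxabicyclo[4.1.0]heptan-2-one, epoxide as in 17 | O=C1CCC[C@]2(C)O[C@]12C | intermediate
19 | 1,6-dimethyl-2-(prop-2-en-1-yl)-7-oxabicyclo[4.1.0]heptan-2-ol, OH cis and allyl trans to the epoxide oxygen | C=CC[C@@]1(O)CCC[C@]2(C)O[C@]12C | intermediate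
20 | (2R,3S)-3-hydroxy-2,3-dimethyl-2-(prop-2-en-1-yl)cyclohexan-1-one | C=CC[C@@]1(C)C(=O)CCC[C@]1(C)O | intermediate
21 | (2R,3S)-2,3-dimethyl-2-(prop-2-en-1-yl)-3-(triethylsilyloxy)cyclohexan-1-one | C=CC[C@@]1(C)C(=O)CCC[C@]1(C)O[Si](CC)(CC)CC | intermediate
22 | (5S,6R)-5,6-dimethyl-6-(prop-2-en-1-yl)-5-(triethylsilyloxy)cyclohex-1-en-1-yl trifluoromethanesulfonate | C=CC[C@@]1(C)C(OS(=O)(=O)C(F)(F)F)=CCC[C@]1(C)O[Si](CC)(CC)CC | intermediate
23 | tert-butyl{3-[(5S,6S)-5,6-dimethyl-6-(prop-2-en-1-yl)-5-(triethylsilyloxy)cyclohex-1-en-1-yl]propoxy}dimethylsilane | C=CC[C@@]1(C)C(CCCO[Si](C)(C)C(C)(C)C)=CCC[C@]1(C)O[Si](CC)(CC)CC | intermediate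
24 | cyclic thexylborane: B-(2,3-dimethylbutan-2-yl) borepane spanning the chain terminus and the ring CH, fused to the cyclohexane | CC(C)C(C)(C)B2CCC[C@@]1(C)[C@H](CCCO[Si](C)(C)C(C)(C)C)[C@@H]2CC[C@]1(C)O[Si](CC)(CC)CC | intermediate (not isolated)
25 | diol: 2-(3-tert-butyldimethylsilyloxypropyl)-3-(3-hydroxypropyl)-3,4-dimethyl-4-(triethylsilyloxy)cyclohexan-1-ol, configuration as in the SMILES | OCCC[C@@]1(C)[C@H](CCCO[Si](C)(C)C(C)(C)C)[C@@H](O)CC[C@]1(C)O[Si](CC)(CC)CC | intermediate
26 | 3-[2-(3-tert-butyldimethylsilyloxypropyl)-1,6-dimethyl-3-oxo-6-(triethylsilyloxy)cyclohexyl]propanal, configuration as in the SMILES | O=CCC[C@@]1(C)[C@H](CCCO[Si](C)(C)C(C)(C)C)C(=O)CC[C@]1(C)O[Si](CC)(CC)CC | intermediate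
27 | 3-(4,4-dibromobut-3-en-1-yl)-2-(3-tert-butyldimethylsilyloxypropyl)-3,4-dimethyl-4-(triethylsilyloxy)cyclohexan-1-one, configuration as in the SMILES | BrC(Br)=CCC[C@@]1(C)[C@H](CCCO[Si](C)(C)C(C)(C)C)C(=O)CC[C@]1(C)O[Si](CC)(CC)CC | intermediate
28 | 1-(prop-1-en-2-yl) carbinol of 27 (either epimer at the carbinol carbon) | BrC(Br)=CCC[C@@]1(C)[C@H](CCCO[Si](C)(C)C(C)(C)C)C(O)(C(C)=C)CC[C@]1(C)O[Si](CC)(CC)CC | intermediate
29 | (2Z)-2-[(2R,3S,4S)-3-(4,4-dibromobut-3-en-1-yl)-2-(3-tert-butyldimethylsilyloxypropyl)-3,4-dimethyl-4-(triethylsilyloxy)cyclohexylidene]propanal | BrC(Br)=CCC[C@@]1(C)[C@H](CCCO[Si](C)(C)C(C)(C)C)/C(=C(/C)C=O)CC[C@]1(C)O[Si](CC)(CC)CC | intermediate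
30 | (1E,3Z)-3-bromodiene: 31 with Br in place of the diene methyl group | C=C1CC[C@H](C)C(C)(C)[C@@H]1/C=C/C(Br)=C/CC[C@@]1(C)[C@H](CCCO[Si](C)(C)C(C)(C)C)/C(=C(/C)C=O)CC[C@]1(C)O[Si](CC)(CC)CC | intermediate
31 | bis-silyl ether of the target (primary OTBS, tertiary OTES) | C=C1CC[C@H](C)C(C)(C)[C@@H]1/C=C/C(C)=C/CC[C@@]1(C)[C@H](CCCO[Si](C)(C)C(C)(C)C)/C(=C(/C)C=O)CC[C@]1(C)O[Si](CC)(CC)CC | intermediate
32 | CNP0155943.1, (2Z)-2-[(2R,3S,4S)-4-hydroxy-2-(3-hydroxypropyl)-3,4-dimethyl-3-{(3E,5E)-4-methyl-6-[(1R,3S)-2,2,3-trimethyl-6-methylidenecyclohexyl]hexa-3,5-dien-1-yl}cyclohexylidene]propanal | C=C1CC[C@H](C)C(C)(C)[C@@H]1/C=C/C(C)=C/CC[C@@]1(C)[C@H](CCCO)/C(=C(/C)C=O)CC[C@]1(C)O | target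

**Count**

Total steps: 29. Longest linear sequence: 16 steps (steps 14–26, then 27–29; the western branch, steps 1–13 then 27–29, is equally long).

**Steps most likely to fail**

Step 9. The primary thionocarbonate adduct may fragment too slowly, so that the chain dies or the stannyl radical adds to the vinyl sulfone; the cyclopropane may also open partly toward the secondary radical, and facial selectivity in the ring closure may be modest. The fallback separates ring opening from radical generation. It sets out from 8: ionic homoallylic ring opening of the cyclopropylcarbinol (Julia olefin synthesis type; TMSBr, ZnBr2, CH2Cl2, −30 °C) should give the tertiary homoallylic bromide F1, in which the exocyclic methylene is already in place and the bromide sits on the gem-dimethyl carbon. Bu3SnH/AIBN then generates the same tertiary radical from a conventional tertiary bromide, and the 6-exo cyclisation onto the vinyl sulfone returns to the route at 10.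

Step 4. C-alkylation of the strained bicyclic enolate by an unactivated primary iodide may be slow, with self-condensation of the lactone and elimination of the iodide competing. The fallback sets out from 4: saponification (KOH), silylation (TBSCl, imidazole) and cleavage of the silyl ester (K2CO3, MeOH) give the cis silyloxy acid F2. Its carboxylate dianion (2 equiv LDA) is alkylated with 4-iodobut-1-ene, anti to the CH2OTBS group, to give the quaternary acid F3, and LiAlH4 reduction returns to the route at 7. This path also avoids the selective silylation of step 6; an epimer at the quaternary carbon would serve equally.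

Step 26. The transposition may give a mixture of enal geometries (poor geometric control at the tetrasubstituted alkene), and the enal may isomerise through its dienol. The fallback sets out from 27: Horner–Wadsworth–Emmons reaction with diethyl (1-cyanoethyl)phosphonate (NaH, THF), followed by base equilibration, should place the small linear cyano group syn to the branched ring CH and give the unsaturated nitrile F4. DIBAL reduction and hydrolysis of the imine then give the (Z)-enal, and the route is rejoined at 29.

**Further compounds**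

F1 | step 9 | tert-butyl{[(2S)-3-bromo-3-methyl-2-[(5E)-6-(phenylsulfonyl)hexa-1,5-dien-2-yl]butyl]oxy}dimethylsilane (tertiary homoallylic bromide) | C=C(CC/C=C/S(=O)(=O)c1ccccc1)[C@@H](CO[Si](C)(C)C(C)(C)C)C(C)(C)Br
F2 | step 4 | cis-3-(tert-butyldimethylsilyloxymethyl)-2,2-dimethylcyclopropane-1-carboxylic acid (ring CH as in 4) | CC1(C)[C@H](CO[Si](C)(C)C(C)(C)C)[C@@H]1C(=O)O
F3 | step 4 | 1-(but-3-en-1-yl)-3-(tert-butyldimethylsilyloxymethyl)-2,2-dimethylcyclopropane-1-carboxylic acid (CO2H cis to CH2OTBS) | CC1(C)[C@H](CO[Si](C)(C)C(C)(C)C)[C@@]1(C(=O)O)CCC=C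
F4 | step 26 | (2Z)-2-[(2R,3S,4S)-3-(4,4-dibromobut-3-en-1-yl)-2-(3-tert-butyldimethylsilyloxypropyl)-3,4-dimethyl-4-(triethylsilyloxy)cyclohexylidene]propanenitrile | BrC(Br)=CCC[C@@]1(C)[C@H](CCCO[Si](C)(C)C(C)(C)C)/C(=C(/C)C#N)CC[C@]1(C)O[Si](CC)(CC)CC
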